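Any D still solid at 20 s is a leftover that has coupled to nothing, so reckon first what can leave the solid.

D 5.0 × 10⁻⁴ M; L 0.500 mM; time 20 s

* amount of X and L.X together at 20 s, in percent of the D charged
* concentration of Z in solution at 2.0 s, in percent of saturation
* the change that raises the amount of X and L.X together at 20 s, in percent of the D charged most ("none" if none brings more than 2 percentage points) (Thursday's / Sunday's / Friday's / Saturday's / none)
* amount of X and L.X together at 20 s, in percent of the D charged, after Friday's

- amounts and yields of X count L.X too
- amounts and yields of Q count G too
- given per volume of solution although it is solid: D, G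
- at the start none of D is in solution
- Z means what is dissolved; the solid is not counted in it
- run time (flask): 20 s

- Thursday's: doubling the dissolution coefficient of step 1, all else as stated
- Sunday's: doubling the solubility in step 3, all else as stated
- Friday's: doubling the amount of L, all else as stated
- Saturday's: doubling the dissolution coefficient of step 3, all else as stated

    G ⇌ Q, rate k1*(cs1 - [Q]) while solid is left; crystals form when [Q] > cs1 (cs1 = 0.082 mM, k1 = 5.8 s⁻¹)
    Z + L → X + Q (k2 = 220 L mol⁻¹ s⁻¹)
    D ⇌ Z, rate k3*(cs3 - [Z]) while solid is left; crystals form when [Z] > cs3 (cs3 = 0.30 mM, k3 = 0.033 s⁻¹)
    L + X ⇌ L.X, settled at all times (K4 = 1100 L mol⁻¹)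

D dissolves at its coefficient times the gap to solubility, so it starts at 0.0198 s⁻¹, as a fraction of the charge per second. Over 20 s that adds up to 39.6 %: the feed budget, the fraction of the charge that dissolving can deliver by the reading into a solution kept empty.

Now count the slowings. With L as charged, Z couples pseudo-first-order at 0.110 s⁻¹, faster than its 0.033 s⁻¹ of push-back on the dissolving. So Z levels off and the feed runs at 0.769 of its start. Levelling takes 6.99 s, and that lag leaves 0.670 of the time counting. That gives 20.4 %. L falls as it couples, and its mean over the run costs 0.898, leaving aside what L.X holds, so I commit to 18.3 %. At 2.0 s the same curve puts Z at 5.75 % of saturation.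

Sunday's doubles the budget and keeps the feed and lag factors, but the L factor drops from 0.898 to 80 percentage points as more L couples, giving 32.5 %. Saturday's doubles the budget too but lowers the factors taken together, giving 29.4 %. Friday's keeps the budget and lifts the factors, giving 25.8 %. My pick is Sunday's, the highest of these.

The forecast, holding that "Dissolution of D limits the rate", says 18.6 %, 5.7 %, Sunday's and 25.8 %, a shade above me on the first. The flask gives 18.6 %, 5.74 %, Sunday's (a gain of 15 points) and 26.3 %.

Against the budget of 39.6 %, this flask had lost 33.2 % of its charge of D from the solid by 20.0 s. At that moment Z was being made 1.23 times as fast as it coupled with L.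

With 2.0 × 10⁻⁴ M of D, the budget becomes 99.0 %. The factors hold no charge of D, and L falls by the same amount, so that flask should reach 45.8 %; it gives 46.6 %.

(The constants are assumed; the result is computed.)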